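**Retrosynthetic overview**
- The last bond made is the spiro C–O bond, formed together with the adjacent meso C–C bond in a dehydrative, dearomative spiroaminalization between a twelve-membered γ-hydroxy ketopyrrolophane and 4-methoxy-2,2'-bipyrrole. This closes the tetrahydropyran and turns ring B into the 2H-pyrrole.
- The ketopyrrolophane comes from a B-alkyl Suzuki macrocyclization (pyrrole C5–CH2 bond) of a 5-bromo-2-acylpyrrole carrying a terminal alkene.
- That acylpyrrole comes from 5-bromo-2-lithio-N-Boc-pyrrole and trans-α-(hept-6-enyl)-γ-valerolactone. (S)-γ-Valerolactone supplies the C–CH3 centre and directs the α-centre.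
- The bipyrrole comes from Suzuki coupling of a pyrrol-2-yl triflate (from 4-methoxy-3-pyrrolin-2-one) with N-Boc-pyrrol-2-ylboronic acid.
- Ring order: ring C (bought as a pyrrole) → twelve-membered ansa ring → rings A and B attached → tetrahydropyran and spiro ring B last.

Assumption: stereodescriptors are those read from the given SMILES (spiro carbon R; O–CH(CH3) S; ring-fusion CH carrying the heptamethylene bridge S; CH carrying ring C S), and step 8 is written for whichever antipode of the phosphoric acid is the matched catalyst.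

**Step 1**
Reactants: 1 (S)-γ-valerolactone; 2 7-bromohept-1-ene
Product: 4 (3S,5S)-3-(hept-6-en-1-yl)-5-methyldihydrofuran-2(3H)-one, via lithium lactone enolate 3 (not isolated)
Conditions: LiN(iPr)2 (1.05 equiv), THF, −78 °C; then 2 (1.3 equiv), DMPU, −78 → −30 °C
Reagents that add atoms: none
Why: Kinetic SN2 alkylation of the lithium enolate of the γ-substituted butyrolactone takes place on the face anti to the C5 methyl group, so the new C3 stereocentre is set trans (3S,5S) by 1,3-induction from the chiral-pool centre, the minor cis isomer being removed by chromatography.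

**Step 2**
Reactants: 5 tert-butyl 1H-pyrrole-1-carboxylate
Product: 6 tert-butyl 2,5-dibromo-1H-pyrrole-1-carboxylate
Conditions: NBS (2.05 equiv), THF, −78 °C → rt, dark
Reagents that add atoms: N-bromosuccinimide, O=C1CCC(=O)N1Br
Why: Electrophilic aromatic bromination of the N-acylpyrrole is α-selective, so two equivalents of NBS give the symmetrical 2,5-dibromide, with no stereocentre involved.

**Step 3**
Reactants: 6 tert-butyl 2,5-dibromo-1H-pyrrole-1-carboxylate; 4 (3S,5S)-3-(hept-6-en-1-yl)-5-methyldihydrofuran-2(3H)-one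
Product: 8 tert-butyl 2-bromo-5-[(2S,4S)-2-(hept-6-en-1-yl)-4-hydroxypentanoyl]-1H-pyrrole-1-carboxylate, via 5-bromo-2-lithio-N-Boc-pyrrole 7 (not isolated)
Conditions: 6 (1.2 equiv), n-BuLi (1.2 equiv), THF, −78 °C, 20 min; then 4, −78 °C, 1 h; AcOH, −78 °C → rt
Reagents that add atoms: none
Why: Mono bromine–lithium exchange gives the 2-lithiopyrrole, whose nucleophilic acyl substitution on the γ-lactone stops at the stable lithium lactolate at −78 °C and releases the γ-hydroxy ketone on cold acetic acid quench, so both existing stereocentres are carried over unchanged and none is created.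

**Step 4**
Reactants: 8 tert-butyl 2-bromo-5-[(2S,4S)-2-(hept-6-en-1-yl)-4-hydroxypentanoyl]-1H-pyrrole-1-carboxylate
Product: 11 (3S)-3-[(2S)-2-hydroxypropyl]-14-azabicyclo[9.2.1]tetradeca-1(13),11-dien-2-one, via alkyl-9-BBN borane 9 (not isolated), via N-Boc ketopyrrolophane 10 (not isolated)
Conditions: 9-BBN-H (2.5 equiv), THF, 0 °C → rt; then slow addition to Pd(dppf)Cl2·CH2Cl2 (10 mol %), AsPh3 (20 mol %), Cs2CO3 (3 equiv), DMF/THF/H2O, 45 °C, 2 mM; then MeOH, rt
Reagents that add atoms: none
Why: Anti-Markovnikov hydroboration of the terminal alkene followed by intramolecular B-alkyl Suzuki–Miyaura coupling under high dilution closes the twelve-membered ansa ring at the pyrrole α-carbon, and the labile N-Boc group of the 2-acylpyrrole is then removed by carbonate-mediated methanolysis, conditions mild enough to leave the α-stereocentre of the ketone untouched while no new stereocentre forms.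

**Step 5**
Reactants: 12 4-methoxy-1,5-dihydro-2H-pyrrol-2-one
Product: 13 tert-butyl 4-methoxy-2-oxo-2,5-dihydro-1H-pyrrole-1-carboxylate
Conditions: Boc2O (1.2 equiv), 4-(dimethylamino)pyridine (10 mol %), MeCN, rt
Reagents that add atoms: di-tert-butyl dicarbonate, CC(C)(C)OC(=O)OC(=O)OC(C)(C)C
Why: Nucleophile-catalysed N-acylation of the lactam N–H by Boc2O activates the ring for γ-enolisation, with no stereocentre involved.

**Step 6**
Reactants: 13 tert-butyl 4-methoxy-2-oxo-2,5-dihydro-1H-pyrrole-1-carboxylate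
Product: 15 tert-butyl 4-methoxy-2-{[(trifluoromethyl)sulfonyl]oxy}-1H-pyrrole-1-carboxylate, via potassium 2-oxidopyrrole 14 (not isolated)
Conditions: KN(SiMe3)2 (1.1 equiv), THF, −78 °C; then PhNTf2 (1.15 equiv), −78 → 0 °C
Reagents that add atoms: N-phenylbis(trifluoromethanesulfonimide), O=S(=O)(N(c1ccccc1)S(=O)(=O)C(F)(F)F)C(F)(F)F
Why: γ-Deprotonation of the N-Boc unsaturated lactam gives the aromatic 2-oxidopyrrole, which is O-sulfonylated by the triflimide in a standard enol triflate formation to give the pyrrol-2-yl triflate, with no stereocentre involved.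

**Step 7**
Reactants: 15 tert-butyl 4-methoxy-2-{[(trifluoromethyl)sulfonyl]oxy}-1H-pyrrole-1-carboxylate; 16 [1-(tert-butoxycarbonyl)-1H-pyrrol-2-yl]boronic acid
Product: 18 4-methoxy-1H,1'H-2,2'-bipyrrole, via bis-N-Boc bipyrrole 17 (not isolated)
Conditions: 16 (1.3 equiv), Pd(PPh3)4 (5 mol %), K2CO3 (2 M aq, 3 equiv), 1,4-dioxane, 85 °C; then NaOMe (3 equiv), MeOH/THF, rt
Reagents that add atoms: none
Why: Suzuki–Miyaura coupling of the heteroaryl triflate with the 2-pyrrolylboronic acid forms the 2,2'-bipyrrole bond and methoxide then cleaves both N-Boc groups by acyl transfer, with no stereocentre involved.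

**Step 8**
Reactants: 11 (3S)-3-[(2S)-2-hydroxypropyl]-14-azabicyclo[9.2.1]tetradeca-1(13),11-dien-2-one; 18 4-methoxy-1H,1'H-2,2'-bipyrrole
Product: 20 premarineosin A, via macrocyclic hydroxy-prodiginine 19 (not isolated)
Conditions: 18 (1.2 equiv), 3,3'-bis(2,4,6-triisopropylphenyl)-1,1'-binaphthyl-2,2'-diyl hydrogen phosphate (20 mol %, the matched antipode), 5 Å MS, toluene, 0.02 M, 40 °C, Ar, dark
Reagents that add atoms: none
Why: Proposed new method: a chiral phosphoric acid-catalysed, redox-neutral dehydrative dearomative spiroaminalization (an interrupted prodiginine condensation) in which the acid first ionises the γ-hydroxy ketone (through its five-membered lactol) to an O-alkyl 2-azafulvenium that is captured at C5 of the bipyrrole and collapses to the twisted meso-substituted prodiginine 19, after which the chromophore-bound phosphate relays a proton to the meso carbon (on the face that gives the trans ring fusion, setting the pyrrolyl-bearing CH as S under matched catalyst control) and the pendant hydroxyl closes the six-membered ring onto the now electrophilic ring B α-carbon through a chair that keeps the ring B nitrogen axial (anomeric effect) and its methoxy-bearing carbon equatorial, fixing the spiro centre as R and forming the key C–O bond while ring A regains aromaticity and the non-basic product releases the catalyst; the closest known reactions are the acid-mediated dipyrrin (prodiginine) condensation of 2-acylpyrroles and the chiral Brønsted acid-catalysed spiroacetalization of hydroxy enol ethers, neither of which has been shown to dearomatise a bipyrrole into a 2H-pyrrole N,O-spiroketal.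

**Compound list**
1 | (S)-γ-valerolactone, (5S)-5-methyldihydrofuran-2(3H)-one | C[C@H]1CCC(=O)O1 | starting material
2 | 7-bromohept-1-ene | C=CCCCCCBr | starting material
3 | lithium (5S)-5-methyl-4,5-dihydrofuran-2-olate | [Li]OC1=CC[C@H](C)O1 | intermediate
4 | (3S,5S)-3-(hept-6-en-1-yl)-5-methyldihydrofuran-2(3H)-one (trans) | O=C1O[C@@H](C)C[C@@H]1CCCCCC=C | intermediate
5 | tert-butyl 1H-pyrrole-1-carboxylate (N-Boc-pyrrole) | CC(C)(C)OC(=O)n1cccc1 | starting material
6 | tert-butyl 2,5-dibromo-1H-pyrrole-1-carboxylate | CC(C)(C)OC(=O)n1c(Br)ccc1Br | intermediate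
7 | tert-butyl 2-bromo-5-lithio-1H-pyrrole-1-carboxylate | CC(C)(C)OC(=O)n1c(Br)ccc1[Li] | intermediate
8 | tert-butyl 2-bromo-5-[(2S,4S)-2-(hept-6-en-1-yl)-4-hydroxypentanoyl]-1H-pyrrole-1-carboxylate | O[C@@H](C)C[C@H](CCCCCC=C)C(=O)c1ccc(Br)n1C(=O)OC(C)(C)C | intermediate
9 | tert-butyl 2-bromo-5-[(2S,4S)-2-[7-(9-borabicyclo[3.3.1]nonan-9-yl)heptyl]-4-hydroxypentanoyl]-1H-pyrrole-1-carboxylate | O[C@@H](C)C[C@H](CCCCCCCB1C2CCCC1CCC2)C(=O)c1ccc(Br)n1C(=O)OC(C)(C)C | intermediate
10 | tert-butyl (3S)-3-[(2S)-2-hydroxypropyl]-2-oxo-14-azabicyclo[9.2.1]tetradeca-1(13),11-diene-14-carboxylate | O[C@@H](C)C[C@@H]1CCCCCCCc2ccc(n2C(=O)OC(C)(C)C)C1=O | intermediate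
11 | (3S)-3-[(2S)-2-hydroxypropyl]-14-azabicyclo[9.2.1]tetradeca-1(13),11-dien-2-one (twelve-membered 2,5-pyrrolophane ketone) | O[C@@H](C)C[C@@H]1CCCCCCCc2ccc([nH]2)C1=O | intermediate
12 | 4-methoxy-1,5-dihydro-2H-pyrrol-2-one | COC1=CC(=O)NC1 | starting material
13 | tert-butyl 4-methoxy-2-oxo-2,5-dihydro-1H-pyrrole-1-carboxylate | COC1=CC(=O)N(C(=O)OC(C)(C)C)C1 | intermediate
14 | potassium 1-(tert-butoxycarbonyl)-4-methoxy-1H-pyrrol-2-olate | COc1cc([O-])n(C(=O)OC(C)(C)C)c1.[K+] | intermediate
15 | tert-butyl 4-methoxy-2-{[(trifluoromethyl)sulfonyl]oxy}-1H-pyrrole-1-carboxylate | COc1cc(OS(=O)(=O)C(F)(F)F)n(C(=O)OC(C)(C)C)c1 | intermediate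
16 | [1-(tert-butoxycarbonyl)-1H-pyrrol-2-yl]boronic acid | CC(C)(C)OC(=O)n1cccc1B(O)O | starting material
17 | di-tert-butyl 4-methoxy-1H,1'H-[2,2'-bipyrrole]-1,1'-dicarboxylate | COc1cc(-c2cccn2C(=O)OC(C)(C)C)n(C(=O)OC(C)(C)C)c1 | intermediate
18 | 4-methoxy-1H,1'H-2,2'-bipyrrole | COc1c[nH]c(-c2ccc[nH]2)c1 | intermediate
19 | (2S)-1-[(3S)-2-[(Z)-3-methoxy-5-(1H-pyrrol-2-yl)-2H-pyrrol-2-ylidene]-14-azabicyclo[9.2.1]tetradeca-1(13),11-dien-3-yl]propan-2-ol (macrocyclic hydroxy-prodiginine) | COC1=CC(c2ccc[nH]2)=N/C1=C3\c4ccc([nH]4)CCCCCCC[C@H]3C[C@H](C)O | intermediate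
20 | premarineosin A (spiro carbon R; O–CH(CH3) S; ring-fusion CH S; pyrrolyl CH S) | COC1=CC(c2ccc[nH]2)=N[C@]12O[C@@H](C)C[C@@H]1CCCCCCCc3ccc([nH]3)[C@H]12 | target

**Step count and risks**
Total step count: 8. Longest linear sequence: 4 steps (1 → 4 → 8 → 11 → 20; the bipyrrole branch 12 → 13 → 15 → 18 → 20 is equally long).

Step 8 (the proposed new step) is the most likely to fail. The cascade may stall at the salt of prodiginine 19, divert reversibly to the five-membered meso ether, or scramble the α-stereocentre through the vinylogous ene tautomer. The fallback uses known chemistry, sets out from 11 and comes back to the route at 20. NaBH4 with CeCl3·7H2O in MeOH at −20 °C reduces the acylpyrrole to the carbinol (3S)-3-[(2S)-2-hydroxypropyl]-14-azabicyclo[9.2.1]tetradeca-1(13),11-dien-2-ol F1 (both carbinol epimers). CF3CO2H (5 mol %) in CH2Cl2 at −40 °C then ionises the carbinol to the 2-azafulvenium, which is captured at C5 of 18 in an ordinary dipyrromethane-type condensation. This gives the leuco compound (2S)-1-[(2S,3S)-2-[3-methoxy-5-(1H-pyrrol-2-yl)-1H-pyrrol-2-yl]-14-azabicyclo[9.2.1]tetradeca-1(13),11-dien-3-yl]propan-2-ol F2, with the minor epimer at the new CH removed by chromatography. Activated MnO2 in CH2Cl2 at rt finally dehydrogenates the electron-rich methoxybipyrrole, and the pendant alcohol captures the resulting cation at the ring B α-carbon to give 20. In this variant the ketone α-centre is never exposed to the prodiginine stage.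

Step 4 is the second risk. The twelve-membered B-alkyl Suzuki closure may give oligomers, and 9-BBN-H may partly reduce the ketone. The fallback sets out from 8 and comes back at 10. Stille coupling with Bu3SnCH=CH2 (Pd(PPh3)4, toluene, 90 °C) gives tert-butyl 2-ethenyl-5-[(2S,4S)-2-(hept-6-en-1-yl)-4-hydroxypentanoyl]-1H-pyrrole-1-carboxylate F3. Ring-closing metathesis with the second-generation Grubbs catalyst RuCl2(H2IMes)(PCy3)(=CHPh) (CH2Cl2, 40 °C, 1 mM) gives the macrocyclic alkene tert-butyl (3S)-3-[(2S)-2-hydroxypropyl]-2-oxo-14-azabicyclo[9.2.1]tetradeca-1(13),9,11-triene-14-carboxylate F4 as an E/Z mixture. H2 (1 atm) over Pd/C in EtOAc saturates the alkene to give 10, which is methanolysed to 11 as in the last operation of step 4.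

Step 3 is the third risk. The liberated alkoxide may take the Boc group from the pyrrole nitrogen, and the aryllithium may enolise the lactone or add twice. The fallback sets out from 4 and comes back at 8. AlMe3 with MeNH(OMe)·HCl (CH2Cl2, 0 °C) opens the lactone to (2S,4S)-2-(hept-6-en-1-yl)-4-hydroxy-N-methoxy-N-methylpentanamide F5. TBSCl and imidazole in DMF give (2S,4S)-4-[(tert-butyldimethylsilyl)oxy]-2-(hept-6-en-1-yl)-N-methoxy-N-methylpentanamide F6. Addition of 7 (from 6 and n-BuLi, THF, −78 °C) stops at the Weinreb chelate and gives tert-butyl 2-bromo-5-[(2S,4S)-4-[(tert-butyldimethylsilyl)oxy]-2-(hept-6-en-1-yl)pentanoyl]-1H-pyrrole-1-carboxylate F7. HF·pyridine in THF at 0 °C removes the silyl group to give 8.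

**Further compounds**
F1 | step 8 | (3S)-3-[(2S)-2-hydroxypropyl]-14-azabicyclo[9.2.1]tetradeca-1(13),11-dien-2-ol (both C2 epimers) | O[C@@H](C)C[C@@H]1CCCCCCCc2ccc([nH]2)C1O
F2 | step 8 | (2S)-1-[(2S,3S)-2-[3-methoxy-5-(1H-pyrrol-2-yl)-1H-pyrrol-2-yl]-14-azabicyclo[9.2.1]tetradeca-1(13),11-dien-3-yl]propan-2-ol | COc1cc(-c2ccc[nH]2)[nH]c1[C@@H]1c3ccc([nH]3)CCCCCCC[C@H]1C[C@H](C)O
F3 | step 4 | tert-butyl 2-ethenyl-5-[(2S,4S)-2-(hept-6-en-1-yl)-4-hydroxypentanoyl]-1H-pyrrole-1-carboxylate | O[C@@H](C)C[C@H](CCCCCC=C)C(=O)c1ccc(C=C)n1C(=O)OC(C)(C)C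
F4 | step 4 | tert-butyl (3S)-3-[(2S)-2-hydroxypropyl]-2-oxo-14-azabicyclo[9.2.1]tetradeca-1(13),9,11-triene-14-carboxylate (E/Z mixture) | O[C@@H](C)C[C@@H]1CCCCCC=Cc2ccc(n2C(=O)OC(C)(C)C)C1=O
F5 | step 3 | (2S,4S)-2-(hept-6-en-1-yl)-4-hydroxy-N-methoxy-N-methylpentanamide | O[C@@H](C)C[C@H](CCCCCC=C)C(=O)N(C)OC
F6 | step 3 | (2S,4S)-4-[(tert-butyldimethylsilyl)oxy]-2-(hept-6-en-1-yl)-N-methoxy-N-methylpentanamide | CC(C)(C)[Si](C)(C)O[C@@H](C)C[C@H](CCCCCC=C)C(=O)N(C)OC
F7 | step 3 | tert-butyl 2-bromo-5-[(2S,4S)-4-[(tert-butyldimethylsilyl)oxy]-2-(hept-6-en-1-yl)pentanoyl]-1H-pyrrole-1-carboxylate | CC(C)(C)[Si](C)(C)O[C@@H](C)C[C@H](CCCCCC=C)C(=O)c1ccc(Br)n1C(=O)OC(C)(C)C
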